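## Retrosynthetic overview

1. The oxirane is made last: target ⇐ oxidation of a C1 carbinol ⇐ hydroxyl-directed epoxidation of a cis-carveol-type allylic alcohol ⇐ 1,2-reduction of a 6-acyloxy enone.
2. Both 3-methylbut-2-enoates go on together onto a 6,8-diol; the C6 hydroxyl comes from α′-hydroxylation of the enone enolate, trans to the side chain.
3. The enone with its free C8 hydroxyl comes from hydrolysis and decarboxylation of a bicyclic β-keto δ-lactone.
4. Key step: that δ-lactone (a temporary tether ring) and the cyclohexenone form together in one flask from an acyclic aldehyde, by enamine oxidation to a dienyl iminium ion, tethered Michael addition (C5–C6) and aldol condensation (C2=C3); C8 relays its configuration to C5 through the lactone.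
5. The acyclic aldehyde comes from 4-methylpent-3-enal, ethynyl(trimethyl)silane (asymmetric alkynylation sets C8), methyl 3-oxopentanoate (tether) and allyl alcohol (ruthenium-catalysed Alder-ene). Ring order: lactone and carbocycle together, then oxirane.

Assumption: the SMILES is read as drawn, i.e. ring centres (1S,3S,4S,6S) with the oxirane cis to the side chain and trans to the ring ester, side-chain carbinol (3R); locants used below are C1 (ring C=O), C2 (methyl-bearing oxirane carbon), C3 (oxirane CH), C4 (CH2), C5 (side-chain-bearing CH), C6 (CH–O), C7 (C=CH2), C8 (side-chain carbinol).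

## Route

Step 1
Reactants: 1 4-methylpent-3-en-1-ol
Product: 2 4-methylpent-3-enal
Conditions: Dess–Martin periodinane, CH2Cl2, 0 °C; used at once as a solution
Reagents that add atoms: none
Why: Dess–Martin oxidation stops at the aldehyde and is mild enough to keep the β,γ-alkene out of conjugation.

Step 2
Reactants: 2 4-methylpent-3-enal; 3 ethynyl(trimethyl)silane
Product: 5 (3R)-6-methylhept-5-en-1-yn-3-ol, via TMS-alkynol 4 (not isolated)
Conditions: Me2Zn, ProPhenol ligand (10 mol%, the enantiomer that gives Si-face addition), Ph3PO (20 mol%), toluene, 0 °C; then MeOH, K2CO3, rt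
Reagents that add atoms: none
Why: Trost-type asymmetric alkynylation, in which the dinuclear zinc–ProPhenol complex delivers the zinc acetylide to the Si face of the aldehyde and so sets the (R) carbinol (C8), after which methanolic carbonate cleaves the C–Si bond.

Step 3
Reactants: 5 (3R)-6-methylhept-5-en-1-yn-3-ol; 6 methyl 3-oxopentanoate
Product: 7 (3R)-6-methylhept-5-en-1-yn-3-yl 3-oxopentanoate
Conditions: 6 (2 equiv), DMAP (20 mol%), toluene, 100 °C, 4 Å molecular sieves
Reagents that add atoms: none
Why: DMAP-promoted transesterification of a β-keto ester (through the acylketene) acylates the secondary alcohol at oxygen, so the stereocentre is untouched.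

Step 4
Reactants: 7 (3R)-6-methylhept-5-en-1-yn-3-yl 3-oxopentanoate; 8 prop-2-en-1-ol
Product: 9 (5R)-8-methyl-4-methylidene-1-oxonon-7-en-5-yl 3-oxopentanoate
Conditions: 8 (3 equiv), [CpRu(MeCN)3]PF6 (5 mol%), acetone, rt
Reagents that add atoms: none
Why: Trost ruthenium-catalysed Alder-ene coupling (ruthenacyclopentene, β-hydride elimination, enol to aldehyde) joins the allyl terminus to the internal alkyne carbon, the branched sense favoured by the propargylic oxygen, and creates the 1,1-disubstituted alkene without forming a stereocentre.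

Step 5
Reactants: 9 (5R)-8-methyl-4-methylidene-1-oxonon-7-en-5-yl 3-oxopentanoate
Product: 12 (3R,4aR)-7-methyl-4-methylidene-3-(3-methylbut-2-en-1-yl)-3,4,4a,5-tetrahydro-1H-isochromene-1,8(8aH)-dione, via dienal 10 (not isolated), via Michael adduct 11 (not isolated)
Conditions: (S)-α,α-diphenylprolinol trimethylsilyl ether (20 mol%), PhCO2H (20 mol%), IBX (1.1 equiv), toluene, rt; then TsOH·H2O (20 mol%), 45 °C
Reagents that add atoms: none
Why: Proposed new method: the amine forms the enamine of 9, IBX dehydrogenates it to the conjugated dienyl iminium ion, and the tethered β-keto ester enol adds 6-exo to the β-carbon through a chair-like transition state with the C8 substituent equatorial, which puts the new C5–C6 bond 1,3-cis to it, the same face the (S)-catalyst leaves open (Si face), while acid then drives aldol condensation of the ethyl ketone onto the released aldehyde to close the cyclohexenone; the closest known reactions are amine-catalysed IBX oxidation of aldehyde enamines followed by Michael addition and the diarylprolinol-ether Michael/aldol-condensation annulation of β-keto esters with enals, and the ring-fusion carbon C6 stays epimerisable and is erased in step 6.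

Step 6
Reactants: 12 (3R,4aR)-7-methyl-4-methylidene-3-(3-methylbut-2-en-1-yl)-3,4,4a,5-tetrahydro-1H-isochromene-1,8(8aH)-dione
Product: 14 (5R)-5-[(3R)-3-hydroxy-6-methylhepta-1,5-dien-2-yl]-2-methylcyclohex-2-en-1-one, via keto acid 13 (not isolated)
Conditions: LiOH (3 equiv), THF/H2O, 40 °C; then 1 M HCl to pH 3, 40 °C
Reagents that add atoms: none
Why: Saponification of the lactone at the acyl carbon (the C8–O bond is not broken, so C8 stays R) followed by decarboxylation of the β-keto acid (acetoacetic-ester ketone cleavage) gives the dienol, which protonates at C6 to the conjugated enone.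

Step 7
Reactants: 14 (5R)-5-[(3R)-3-hydroxy-6-methylhepta-1,5-dien-2-yl]-2-methylcyclohex-2-en-1-one
Product: 15 (5S,6S)-6-hydroxy-5-[(3R)-3-hydroxy-6-methylhepta-1,5-dien-2-yl]-2-methylcyclohex-2-en-1-one
Conditions: NaN(SiMe3)2 (2.3 equiv), THF, −78 °C; 2-(phenylsulfonyl)-3-phenyloxaziridine (1.3 equiv), −78 °C; then AcOH
Reagents that add atoms: 2-(phenylsulfonyl)-3-phenyloxaziridine O=S(=O)(c1ccccc1)N1OC1c1ccccc1
Why: Kinetic α′-deprotonation gives the cross-conjugated dienolate (the C8 alkoxide is inert), and Davis enolate oxidation takes place on the face anti to the neighbouring C5 side chain, giving the trans (6S) ketol, which is also the diequatorial, thermodynamically preferred epimer.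

Step 8
Reactants: 15 (5S,6S)-6-hydroxy-5-[(3R)-3-hydroxy-6-methylhepta-1,5-dien-2-yl]-2-methylcyclohex-2-en-1-one; 16 3-methylbut-2-enoyl chloride
Product: 17 (1S,6S)-3-methyl-6-{(3R)-6-methyl-3-[(3-methylbut-2-enoyl)oxy]hepta-1,5-dien-2-yl}-2-oxocyclohex-3-en-1-yl 3-methylbut-2-enoate
Conditions: 16 (3 equiv), pyridine, DMAP (10 mol%), CH2Cl2, 0 °C
Reagents that add atoms: none
Why: DMAP-catalysed acylation through the acylpyridinium esterifies both secondary hydroxyls with retention, and the weak base and low temperature limit deconjugation of the acid chloride.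

Step 9
Reactants: 17 (1S,6S)-3-methyl-6-{(3R)-6-methyl-3-[(3-methylbut-2-enoyl)oxy]hepta-1,5-dien-2-yl}-2-oxocyclohex-3-en-1-yl 3-methylbut-2-enoate
Product: 18 (1S,2S,6S)-2-hydroxy-3-methyl-6-{(3R)-6-methyl-3-[(3-methylbut-2-enoyl)oxy]hepta-1,5-dien-2-yl}cyclohex-3-en-1-yl 3-methylbut-2-enoate
Conditions: NaBH4, CeCl3·7H2O, MeOH, −78 °C
Reagents that add atoms: none
Why: Luche 1,2-reduction delivers hydride along the axial trajectory of the half-chair that holds both substituents equatorial, giving the equatorial C1 alcohol cis to the C5 side chain and trans to the C6 ester (as in carvone to cis-carveol), with esters and isolated alkenes untouched.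

Step 10
Reactants: 18 (1S,2S,6S)-2-hydroxy-3-methyl-6-{(3R)-6-methyl-3-[(3-methylbut-2-enoyl)oxy]hepta-1,5-dien-2-yl}cyclohex-3-en-1-yl 3-methylbut-2-enoate
Product: 19 (1R,2R,3S,4S,6S)-2-hydroxy-1-methyl-4-{(3R)-6-methyl-3-[(3-methylbut-2-enoyl)oxy]hepta-1,5-dien-2-yl}-7-oxabicyclo[4.1.0]heptan-3-yl 3-methylbut-2-enoate
Conditions: VO(acac)2 (5 mol%), t-BuOOH (1.5 equiv), CH2Cl2, 0 °C to rt
Reagents that add atoms: tert-butyl hydroperoxide CC(C)(C)OO
Why: Hydroxyl-directed vanadium-catalysed epoxidation (Sharpless–Michaelson) delivers oxygen from the vanadate ester of the C1 alcohol to the same face of the only allylic-alcohol alkene, so the oxirane forms cis to the C1 hydroxyl and hence cis to the side chain and trans to the C6 ester, while the other alkenes lack a free allylic hydroxyl or are electron-poor.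

Step 11
Reactants: 19 (1R,2R,3S,4S,6S)-2-hydroxy-1-methyl-4-{(3R)-6-methyl-3-[(3-methylbut-2-enoyl)oxy]hepta-1,5-dien-2-yl}-7-oxabicyclo[4.1.0]heptan-3-yl 3-methylbut-2-enoate
Product: 20 (1S,3S,4S,6S)-1-methyl-4-{(3R)-6-methyl-3-[(3-methylbut-2-enoyl)oxy]hepta-1,5-dien-2-yl}-2-oxo-7-oxabicyclo[4.1.0]heptan-3-yl 3-methylbut-2-enoate
Conditions: Dess–Martin periodinane, CH2Cl2, 0 °C to rt
Reagents that add atoms: none
Why: Dess–Martin oxidation converts the secondary alcohol into the ketone under near-neutral conditions that leave the oxirane, both esters and all alkenes intact and touch no stereocentre.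

## Compound list

1 | 4-methylpent-3-en-1-ol | CC(C)=CCCO | starting material
2 | 4-methylpent-3-enal | CC(C)=CCC=O | intermediate
3 | ethynyl(trimethyl)silane | C#C[Si](C)(C)C | starting material
4 | (3R)-6-methyl-1-(trimethylsilyl)hept-5-en-1-yn-3-ol | C[Si](C)(C)C#C[C@@H](CC=C(C)C)O | intermediate (not isolated)
5 | (3R)-6-methylhept-5-en-1-yn-3-ol | C#C[C@@H](CC=C(C)C)O | intermediate
6 | methyl 3-oxopentanoate | CCC(=O)CC(=O)OC | starting material
7 | (3R)-6-methylhept-5-en-1-yn-3-yl 3-oxopentanoate | C#C[C@@H](CC=C(C)C)OC(=O)CC(=O)CC | intermediate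
8 | prop-2-en-1-ol (allyl alcohol) | C=CCO | starting material
9 | (5R)-8-methyl-4-methylidene-1-oxonon-7-en-5-yl 3-oxopentanoate | O=CCCC(=C)[C@@H](CC=C(C)C)OC(=O)CC(=O)CC | intermediate
10 | (2E,5R)-8-methyl-4-methylidene-1-oxonona-2,7-dien-5-yl 3-oxopentanoate | O=C/C=C/C(=C)[C@@H](CC=C(C)C)OC(=O)CC(=O)CC | intermediate (not isolated)
11 | 2-[(4R,6R)-5-methylidene-6-(3-methylbut-2-en-1-yl)-2-oxo-3-propanoyloxan-4-yl]acetaldehyde (C3 epimers and enol) | O=CC[C@H]1C(=C)[C@@H](CC=C(C)C)OC(=O)C1C(=O)CC | intermediate (not isolated)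
12 | (3R,4aR)-7-methyl-4-methylidene-3-(3-methylbut-2-en-1-yl)-3,4,4a,5-tetrahydro-1H-isochromene-1,8(8aH)-dione (C8a epimers and enol; 3- and 4a-substituents cis on the lactone) | C=C1[C@@H](CC=C(C)C)OC(=O)C2C(=O)C(C)=CC[C@@H]12 | intermediate
13 | (6R)-6-[(3R)-3-hydroxy-6-methylhepta-1,5-dien-2-yl]-3-methyl-2-oxocyclohex-3-ene-1-carboxylic acid (C1 epimers) | C=C([C@@H](CC=C(C)C)O)[C@@H]1CC=C(C)C(=O)C1C(=O)O | intermediate (not isolated)
14 | (5R)-5-[(3R)-3-hydroxy-6-methylhepta-1,5-dien-2-yl]-2-methylcyclohex-2-en-1-one | C=C([C@@H](CC=C(C)C)O)[C@@H]1CC=C(C)C(=O)C1 | intermediate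
15 | (5S,6S)-6-hydroxy-5-[(3R)-3-hydroxy-6-methylhepta-1,5-dien-2-yl]-2-methylcyclohex-2-en-1-one (6-OH trans to side chain) | C=C([C@@H](CC=C(C)C)O)[C@@H]1CC=C(C)C(=O)[C@H]1O | intermediate
16 | 3-methylbut-2-enoyl chloride | CC(C)=CC(=O)Cl | starting material
17 | (1S,6S)-3-methyl-6-{(3R)-6-methyl-3-[(3-methylbut-2-enoyl)oxy]hepta-1,5-dien-2-yl}-2-oxocyclohex-3-en-1-yl 3-methylbut-2-enoate | C=C([C@@H](CC=C(C)C)OC(=O)C=C(C)C)[C@@H]1CC=C(C)C(=O)[C@H]1OC(=O)C=C(C)C | intermediate
18 | (1S,2S,6S)-2-hydroxy-3-methyl-6-{(3R)-6-methyl-3-[(3-methylbut-2-enoyl)oxy]hepta-1,5-dien-2-yl}cyclohex-3-en-1-yl 3-methylbut-2-enoate (OH cis to side chain, trans to ring ester) | C=C([C@@H](CC=C(C)C)OC(=O)C=C(C)C)[C@@H]1CC=C(C)[C@H](O)[C@H]1OC(=O)C=C(C)C | intermediate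
19 | (1R,2R,3S,4S,6S)-2-hydroxy-1-methyl-4-{(3R)-6-methyl-3-[(3-methylbut-2-enoyl)oxy]hepta-1,5-dien-2-yl}-7-oxabicyclo[4.1.0]heptan-3-yl 3-methylbut-2-enoate (oxirane cis to OH and side chain) | C=C([C@@H](CC=C(C)C)OC(=O)C=C(C)C)[C@@H]1C[C@@H]2O[C@]2(C)[C@H](O)[C@H]1OC(=O)C=C(C)C | intermediate
20 | (1S,3S,4S,6S)-1-methyl-4-{(3R)-6-methyl-3-[(3-methylbut-2-enoyl)oxy]hepta-1,5-dien-2-yl}-2-oxo-7-oxabicyclo[4.1.0]heptan-3-yl 3-methylbut-2-enoate (CNP0140369.1) | C=C([C@@H](CC=C(C)C)OC(=O)C=C(C)C)[C@@H]1C[C@@H]2O[C@]2(C)C(=O)[C@H]1OC(=O)C=C(C)C | target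

## Step count and risks

Total step count: 11. Longest linear sequence: 11 (1 to 20).

The three steps most likely to fail are 5, 2 and 7.

Step 5 is the least precedented. IBX may attack the β-keto ester or the product. The ester tether must adopt its less favoured rotamer to cyclise. The enol may add to the methylidene terminus (1,6) instead of C5. This fallback sets out from 5 and also replaces step 4. Markovnikov bromoboration–protodeboronation of 5 (B-bromo-9-BBN, then AcOH) gives (3R)-2-bromo-6-methylhepta-1,5-dien-3-ol F3. Heck coupling with acrolein (Pd(OAc)2, Bu4NCl, NaHCO3, DMF) gives (2E,5R)-5-hydroxy-8-methyl-4-methylidenenona-2,7-dienal F4. The same (S)-prolinol ether then catalyses an intermolecular Michael addition of 6 to F4, giving methyl (3R,5R)-5-hydroxy-8-methyl-4-methylidene-3-(2-oxoethyl)-2-propanoylnon-7-enoate F5. TsOH then closes both rings, by aldol condensation and by lactonisation of the C8 hydroxyl onto the methyl ester. The detour comes back to the route at 12, with no oxidant and with the lactone formed after the C–C bond instead of before it.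

Step 2 uses an enolisable β,γ-unsaturated aldehyde, which may self-condense or isomerise under the zinc/amine conditions and erode yield and ee. This fallback sets out from 2. Addition of lithium (trimethylsilyl)acetylide gives racemic 6-methyl-1-(trimethylsilyl)hept-5-en-1-yn-3-ol F1. Oxidation (MnO2 or Dess–Martin periodinane) gives 6-methyl-1-(trimethylsilyl)hept-5-en-1-yn-3-one F2. Noyori transfer hydrogenation (RuCl[(R,R)-TsDPEN](p-cymene), i-PrOH) then sets the carbinol by reduction instead of addition. It comes back to the route at 4, which is desilylated to 5 as in step 2.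

Step 7 relies on regioselective α′-enolisation of a dianion and on facial control by one neighbouring substituent; γ-deprotonation, addition of the enolate to the sulfonylimine by-product or a cis/trans mixture are possible. This fallback sets out from 12 and moves the oxygenation to the stage where C6 is doubly activated. Hydroxylation of the β-keto lactone with the same oxaziridine and K2CO3 gives (3R,4aS)-8a-hydroxy-7-methyl-4-methylidene-3-(3-methylbut-2-en-1-yl)-3,4,4a,5-tetrahydro-1H-isochromene-1,8(8aH)-dione F6. LiOH hydrolysis and acidification then decarboxylate the α-hydroxy β-keto acid (acetolactate-type) through the enediol. It comes back to the route at 15, the trans ketol being the stable epimer, and skips 14.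

## Further compounds

F1 | step 2 | 6-methyl-1-(trimethylsilyl)hept-5-en-1-yn-3-ol (racemic) | C[Si](C)(C)C#CC(CC=C(C)C)O
F2 | step 2 | 6-methyl-1-(trimethylsilyl)hept-5-en-1-yn-3-one | C[Si](C)(C)C#CC(=O)CC=C(C)C
F3 | step 5 | (3R)-2-bromo-6-methylhepta-1,5-dien-3-ol | C=C(Br)[C@@H](CC=C(C)C)O
F4 | step 5 | (2E,5R)-5-hydroxy-8-methyl-4-methylidenenona-2,7-dienal | O=C/C=C/C(=C)[C@@H](CC=C(C)C)O
F5 | step 5 | methyl (3R,5R)-5-hydroxy-8-methyl-4-methylidene-3-(2-oxoethyl)-2-propanoylnon-7-enoate (C2 epimers) | CCC(=O)C(C(=O)OC)[C@@H](CC=O)C(=C)[C@@H](CC=C(C)C)O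
F6 | step 7 | (3R,4aS)-8a-hydroxy-7-methyl-4-methylidene-3-(3-methylbut-2-en-1-yl)-3,4,4a,5-tetrahydro-1H-isochromene-1,8(8aH)-dione (C8a epimers) | C=C1[C@@H](CC=C(C)C)OC(=O)C2(O)C(=O)C(C)=CC[C@@H]12
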